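(All constants come from no measurement; the rest is arithmetic.)

One percent here means one percent of the substrate charged, so the flasks below stand on a single scale.

| flask | substrate | coupling partner | temperature | time |
|---|---|---|---|---|
| dusk | 0.050 M | 0.150 M | 45 °C | 80 s |
| winter | 0.050 M | 0.150 M | 5 °C | 80 s |
| autumn | 0.050 M | 0.150 M | 25 °C | 80 s |
| summer | 0.050 M | 0.150 M | −15 °C | 80 s |

    substrate + coupling partner → first product (k1 = 1.0 M⁻¹ s⁻¹, Ea1 = 62.0 kJ mol⁻¹)
    substrate + coupling partner → other mono adduct (k2 = 1.6 M⁻¹ s⁻¹, Ea2 = 37.0 kJ mol⁻¹)
    coupling partner + first product → double product (k3 = 0.014 M⁻¹ s⁻¹, Ea3 = 63.0 kJ mol⁻¹)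
    coupling partner + other mono adduct → double product (k4 = 0.019 M⁻¹ s⁻¹, Ea4 = 63.0 kJ mol⁻¹)
    coupling partner → decomposed reagent (k5 = 0.0023 s⁻¹, Ea5 = 85.0 kJ mol⁻¹)
    coupling partner ⇌ dormant form (K6 = 0.99, k6 = 0.021 s⁻¹, Ea6 = 75.0 kJ mol⁻¹, ΔH6 = −51.0 kJ mol⁻¹)
    (constants at 25 °C)

- which flask leads in amount of first product, in percent of the substrate charged ("all alike" within 1.5 percentage points) (dusk / winter / autumn / summer / all alike)
- how much first product is there at the end, in percent of the substrate charged: dusk
- how much first product is there at the end, in percent of the substrate charged: winter
- how much first product is there at the end, in percent of the substrate charged: autumn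
- how much first product is there at the end, in percent of the substrate charged: summer

- constants are those at 25 °C; use the activation energies and enthalpies for any other temperature

Look at the first two steps. Both rates carry c(substrate)·c(coupling partner), so when you divide one by the other, the concentrations and the time drop out. A quantity of temperature remains:

split share = k of the first step / (k of the first step + k of the second step)

Each k moves from 25 °C by its own Arrhenius factor. The first step has the higher barrier, 62.0 kJ mol⁻¹ against 37.0 kJ mol⁻¹, so heat favours it.

dusk: 54.1 %
autumn: 38.5 %
winter: 23.2 %
summer: 11.6 %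

This split share, the part of the converted substrate that leaves by the first step, is the selectivity factor written as a share. It is my first way to the dusk number. In the dusk flask, substrate falls by a factor e in about 0.749 s, far shorter than the run. So the share is the dusk ceiling.

My second way follows the first product after it forms. Its loss depends on the dose, the time integral of c(coupling partner). At dusk, 0.100 M of coupling partner remains once each substrate has taken one. The dormant equilibrium, 0.272, relaxes in 1.05 s, so it keeps 78.6 % of that pool free.

decay constant at dusk: 0.0199 s⁻¹
decay of the pool: 0.0156 s⁻¹
dose: 3.59 M·s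
constant of the further addition: 0.0692 M⁻¹ s⁻¹
surviving part: 78.0 %

Share times survival gives dusk 42.2 %. The two ways part by 12 percentage points, and the first one cheats: it lets every first product survive.

Winter needs about 9.36 s per factor e, and autumn 2.56 s. I count the dose generously in winter, as the whole charge for the whole time, and the same way as dusk in autumn:

winter: 22.6 %
autumn: 36.4 %

For summer I reckon a conversion as well as a share. The two summer constants sum to 0.179 M⁻¹ s⁻¹. Taking a mean c(coupling partner) of 0.125 M gives a conversion of 83.3 %, so summer comes to 9.65 %.

My ranking: dusk.

The forecast names dusk, with dusk 43.7 %, winter 22.8 %, autumn 35.8 % and summer 9.5 %. Its grounds are that the higher barrier “means heat shifts the split strongly towards it”. Its dusk figure stands above mine.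

The simulation gives dusk as the leader, with dusk 43.4 %, winter 22.8 %, autumn 36.2 % and summer 9.54 %. In the dusk flask, double product stood at 15.8 % after 40.0 s and 22.6 % after 80.0 s. Apply the split share of 54.1 % to the 77.4 % of substrate outside double product, and you get 41.9 % for dusk. A flask like dusk kept at 60 °C has a split share of 64.3 %. On its 79.4 % outside double product, that gives 51.1 %, and that flask holds 52.4 %.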